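**Plan**

Locants: C1–C9 are the nonadienyl chain of the alcohol part, counted from the ester oxygen; C1'–C6' are the ring carbons, C1' being the stereocentre.

- Retrosynthesis: cut the oleate C(=O)–O bond first. Then cut C8–C9 after placing a CO2H helper on C9, which makes an Ireland–Claisen retron (C9 is α, C7=C6 is γ,δ). Last, cut C9–C1' through a second Claisen retron (C9 is α, ring C2'=C3' is γ,δ).
- Enabling feature: C9 lies between two allylic carbons, C8 (allylic to C6=C7) and ring C1' (allylic to C2'=C3' of the cyclohexene). One acetate unit can therefore be delivered by two successive [3,3] shifts and its carboxyl then removed.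
- Forward: the ring is bought as 2,4,4-trimethylcyclohex-2-enone. A Johnson–Claisen rearrangement attaches CH2CO2Et at C1'; the derived acid is tethered as an ester to a geraniol-derived 2-methylalk-1-en-3-ol; the Ireland–Claisen rearrangement forms C8–C9 and the 6E olefin. Barton decarboxylation, desilylation and oleoylation finish the route.
- Stereochemistry: (S)-C1' comes from a CBS reduction to the (R)-allylic alcohol followed by suprafacial 1,3-transfer in the Johnson–Claisen step. 2E comes from geraniol, 6E from the chair transition state of the key step, and 9Z from oleic acid.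

Key step: step 8

Remark: the carbinol carbon of 8–10 and the helper-bearing C9 of 11–14 are carried as mixtures, because step 8 makes the first sp2 and step 9 makes the second a CH2 group. Conjugate bases and metal salts present before work-up (enolates, alkoxides, carboxylates) are not counted as separate compounds.

**Route**

Step 1
Reactants: 1 2,4,4-trimethylcyclohex-2-en-1-one
Product: 2 (1R)-2,4,4-trimethylcyclohex-2-en-1-ol
Conditions: (S)-Me-CBS (10 mol %), BH3·SMe2, THF, 0 °C, slow addition of 1; aq. work-up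
Reagents that add atoms: none
Why: Corey–Bakshi–Shibata reduction, in which the α-methylvinyl branch acts as the large group, so the (S)-oxazaborolidine should deliver hydride to the face that gives the (R)-carbinol, as with other 2-substituted cyclohex-2-enones.

Step 2
Reactants: 2 (1R)-2,4,4-trimethylcyclohex-2-en-1-ol
Product: 4 ethyl 2-[(1S)-2,6,6-trimethylcyclohex-2-en-1-yl]acetate, via mixed ketene acetal 3 (not isolated)
Conditions: MeC(OEt)3 (excess), EtCO2H (cat.), 140 °C, EtOH distilled off
Reagents that add atoms: triethyl orthoacetate, CC(OCC)(OCC)OCC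
Why: Johnson–Claisen orthoester rearrangement, whose [3,3] shift is suprafacial on the cyclohexene, so the new C1'–C9 bond forms on the ring face from which the C–O bond leaves and the (R)-carbinol centre is relayed to (S)-C1' beside the gem-dimethyl carbon.

Step 3
Reactants: 4 ethyl 2-[(1S)-2,6,6-trimethylcyclohex-2-en-1-yl]acetate
Product: 5 2-[(1S)-2,6,6-trimethylcyclohex-2-en-1-yl]acetic acid
Conditions: KOH, EtOH/H2O, reflux; then 1 M HCl
Reagents that add atoms: potassium hydroxide, [K+].[OH-]
Why: Ester saponification, which leaves C1' untouched because it is β to the carbonyl and cannot epimerise by enolisation.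

Step 4
Reactants: 6 geraniol
Product: 7 tert-butyl{[(2E)-3,7-dimethylocta-2,6-dien-1-yl]oxy}diphenylsilane
Conditions: TBDPSCl, imidazole, DMF, 0 °C → rt
Reagents that add atoms: tert-butyl(chloro)diphenylsilane, CC(C)(C)[Si](Cl)(c1ccccc1)c1ccccc1
Why: Standard silylation of a primary allylic alcohol, giving an ether with no acidic site that should survive peracid, aluminium amide, LDA and radical conditions.

Step 5
Reactants: 7 tert-butyl{[(2E)-3,7-dimethylocta-2,6-dien-1-yl]oxy}diphenylsilane
Product: 8 tert-butyl{[(2E)-5-(3,3-dimethyloxiran-2-yl)-3-methylpent-2-en-1-yl]oxy}diphenylsilane (racemic)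
Conditions: mCPBA (1.0 equiv), CH2Cl2, −20 → 0 °C
Reagents that add atoms: 3-chloroperbenzoic acid, OOC(=O)c1cccc(Cl)c1
Why: Prilezhaev epoxidation, expected to favour the distal 6,7-olefin because the 2,3-olefin is deactivated inductively by the allylic silyloxy group; the new stereocentre is racemic and is erased in step 8.

Step 6
Reactants: 8 tert-butyl{[(2E)-5-(3,3-dimethyloxiran-2-yl)-3-methylpent-2-en-1-yl]oxy}diphenylsilane
Product: 9 (6E)-8-[(tert-butyldiphenylsilyl)oxy]-2,6-dimethylocta-1,6-dien-3-ol (racemic)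
Conditions: Et2Al(TMP) (from LiTMP and Et2AlCl), toluene, 0 °C; aq. Rochelle salt
Reagents that add atoms: none
Why: Yamamoto aluminium amide isomerisation of an epoxide to an allylic alcohol, in which aluminium binds the oxygen, the more substituted C–O bond loosens and the amide removes a syn methyl proton, which should give the 2-methylalk-1-en-3-ol and not the tertiary allylic alcohol.

Step 7
Reactants: 5 2-[(1S)-2,6,6-trimethylcyclohex-2-en-1-yl]acetic acid; 9 (6E)-8-[(tert-butyldiphenylsilyl)oxy]-2,6-dimethylocta-1,6-dien-3-ol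
Product: 10 (6E)-8-[(tert-butyldiphenylsilyl)oxy]-2,6-dimethylocta-1,6-dien-3-yl 2-[(1S)-2,6,6-trimethylcyclohex-2-en-1-yl]acetate (both epimers at the carbinol carbon)
Conditions: DCC, DMAP (cat.), CH2Cl2, 0 °C → rt
Reagents that add atoms: none
Why: Steglich esterification, which acylates the secondary allylic alcohol without allylic transposition and so installs the ester tether that places C9 and C8 in a 1,6-relationship.

Step 8
Reactants: 10 (6E)-8-[(tert-butyldiphenylsilyl)oxy]-2,6-dimethylocta-1,6-dien-3-yl 2-[(1S)-2,6,6-trimethylcyclohex-2-en-1-yl]acetate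
Product: 13 (4E,8E)-10-[(tert-butyldiphenylsilyl)oxy]-4,8-dimethyl-2-[(1S)-2,6,6-trimethylcyclohex-2-en-1-yl]deca-4,8-dienoic acid (both C2 epimers), via silyl ketene acetal 11 (not isolated), via trimethylsilyl ester 12 (not isolated)
Conditions: LDA, THF, −78 °C; TMSCl, −78 °C → rt, then 50 °C; 1 M HCl work-up
Reagents that add atoms: chlorotrimethylsilane, C[Si](C)(C)Cl (its Me3Si group stands in 11 and 12 only; 13 keeps none of it)
Why: Kinetic deprotonation of the only enolisable position of 10 (the CH2 between the carbonyl and ring C1') and O-silylation give ketene acetal 11, whose acetal carbon (C9) and the terminal CH2 of the isopropenyl group (C8) bond in a concerted suprafacial [3,3] shift through a six-membered chair while the allylic C6–O bond breaks, turning the tether into the C8–C9 bond and a carboxyl helper on C9. The closest known reaction type is the Ireland–Claisen rearrangement of esters of 2-methylalk-1-en-3-ols, the standard entry to E-trisubstituted olefins in acyclic terpenoid chains. No ring is closed; only the six-membered pericyclic array forms. The new C9 stereocentre is not controlled and need not be, since step 9 makes C9 a CH2 group, while ring C1' is a spectator that is β to the carbonyl and is not deprotonated. The selectivity that matters is the E geometry of the new C6=C7 olefin, which the chair should secure by placing the C5 chain on the carbinol carbon equatorial, away from a 1,3-diaxial clash with the silyloxy group of the ketene acetal; the regiochemistry is fixed because the shift can only end at C8. Chemoselectivity rests on the C1 oxygen being carried as a silyl ether with no acidic site, which is why the oleate is attached only after this step.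

Step 9
Reactants: 13 (4E,8E)-10-[(tert-butyldiphenylsilyl)oxy]-4,8-dimethyl-2-[(1S)-2,6,6-trimethylcyclohex-2-en-1-yl]deca-4,8-dienoic acid
Product: 15 tert-butyl{[(2E,6E)-3,7-dimethyl-9-[(1S)-2,6,6-trimethylcyclohex-2-en-1-yl]nona-2,6-dien-1-yl]oxy}diphenylsilane, via O-acyl thiohydroxamate 14 (not isolated)
Conditions: 1-hydroxypyridine-2(1H)-thione, DCC, DMAP (cat.), CH2Cl2, rt, dark; then t-BuSH (large excess), hν (W lamp), PhH, rt
Reagents that add atoms: 1-hydroxypyridine-2(1H)-thione, ON1C=CC=CC1=S (its atoms stand in 14 only; 15 gains hydrogen alone, from t-BuSH)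
Why: Barton reductive decarboxylation, in which photolysis of the thiohydroxamate ester releases CO2 and a secondary C9 radical that the concentrated thiol should reduce much faster than it can attack either homoallylic olefin, removing the helper and leaving C9 as CH2.

Step 10
Reactants: 15 tert-butyl{[(2E,6E)-3,7-dimethyl-9-[(1S)-2,6,6-trimethylcyclohex-2-en-1-yl]nona-2,6-dien-1-yl]oxy}diphenylsilane
Product: 16 (2E,6E)-3,7-dimethyl-9-[(1S)-2,6,6-trimethylcyclohex-2-en-1-yl]nona-2,6-dien-1-ol
Conditions: TBAF, THF, 0 °C → rt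
Reagents that add atoms: none
Why: Fluoride-induced cleavage of the silyl ether, which touches neither the olefins nor C1'.

Step 11
Reactants: 16 (2E,6E)-3,7-dimethyl-9-[(1S)-2,6,6-trimethylcyclohex-2-en-1-yl]nona-2,6-dien-1-ol; 17 oleic acid
Product: 18 (2E,6E)-3,7-dimethyl-9-[(1S)-2,6,6-trimethylcyclohex-2-en-1-yl]nona-2,6-dien-1-yl (9Z)-octadec-9-enoate
Conditions: DCC, DMAP (cat.), CH2Cl2, 0 °C → rt
Reagents that add atoms: none
Why: Steglich esterification of a primary allylic alcohol under neutral conditions, placed last so that the Z-olefin and the second ester never meet LDA or thiyl radicals.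

**Compound list**

1 | 2,4,4-trimethylcyclohex-2-en-1-one | CC1=CC(C)(C)CCC1=O | starting material
2 | (1R)-2,4,4-trimethylcyclohex-2-en-1-ol | O[C@H]1C(C)=CC(C)(C)CC1 | intermediate
3 | 1-ethoxy-1-{[(1R)-2,4,4-trimethylcyclohex-2-en-1-yl]oxy}ethene (mixed ketene acetal, not isolated) | C=C(OCC)O[C@H]1C(C)=CC(C)(C)CC1 | intermediate
4 | ethyl 2-[(1S)-2,6,6-trimethylcyclohex-2-en-1-yl]acetate | CCOC(=O)C[C@@H]1C(C)=CCCC1(C)C | intermediate
5 | 2-[(1S)-2,6,6-trimethylcyclohex-2-en-1-yl]acetic acid | OC(=O)C[C@@H]1C(C)=CCCC1(C)C | intermediate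
6 | geraniol, (2E)-3,7-dimethylocta-2,6-dien-1-ol | CC(C)=CCC/C(C)=C/CO | starting material
7 | tert-butyl{[(2E)-3,7-dimethylocta-2,6-dien-1-yl]oxy}diphenylsilane | CC(C)=CCC/C(C)=C/CO[Si](c1ccccc1)(c1ccccc1)C(C)(C)C | intermediate
8 | tert-butyl{[(2E)-5-(3,3-dimethyloxiran-2-yl)-3-methylpent-2-en-1-yl]oxy}diphenylsilane (racemic) | CC1(C)OC1CC/C(C)=C/CO[Si](c1ccccc1)(c1ccccc1)C(C)(C)C | intermediate
9 | (6E)-8-[(tert-butyldiphenylsilyl)oxy]-2,6-dimethylocta-1,6-dien-3-ol (racemic) | C=C(C)C(O)CC/C(C)=C/CO[Si](c1ccccc1)(c1ccccc1)C(C)(C)C | intermediate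
10 | (6E)-8-[(tert-butyldiphenylsilyl)oxy]-2,6-dimethylocta-1,6-dien-3-yl 2-[(1S)-2,6,6-trimethylcyclohex-2-en-1-yl]acetate (both carbinol epimers) | C=C(C)C(CC/C(C)=C/CO[Si](c1ccccc1)(c1ccccc1)C(C)(C)C)OC(=O)C[C@@H]1C(C)=CCCC1(C)C | intermediate
11 | trimethylsilyl ketene acetal of 10 (not isolated) | C=C(C)C(CC/C(C)=C/CO[Si](c1ccccc1)(c1ccccc1)C(C)(C)C)OC(O[Si](C)(C)C)=C[C@@H]1C(C)=CCCC1(C)C | intermediate
12 | trimethylsilyl ester of 13 (not isolated) | C[Si](C)(C)OC(=O)C(C/C(C)=C/CC/C(C)=C/CO[Si](c1ccccc1)(c1ccccc1)C(C)(C)C)[C@@H]1C(C)=CCCC1(C)C | intermediate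
13 | (4E,8E)-10-[(tert-butyldiphenylsilyl)oxy]-4,8-dimethyl-2-[(1S)-2,6,6-trimethylcyclohex-2-en-1-yl]deca-4,8-dienoic acid (both C2 epimers) | OC(=O)C(C/C(C)=C/CC/C(C)=C/CO[Si](c1ccccc1)(c1ccccc1)C(C)(C)C)[C@@H]1C(C)=CCCC1(C)C | intermediate
14 | 2-thioxopyridin-1(2H)-yl ester of 13 (O-acyl thiohydroxamate, not isolated) | S=C2C=CC=CN2OC(=O)C(C/C(C)=C/CC/C(C)=C/CO[Si](c1ccccc1)(c1ccccc1)C(C)(C)C)[C@@H]1C(C)=CCCC1(C)C | intermediate
15 | tert-butyl{[(2E,6E)-3,7-dimethyl-9-[(1S)-2,6,6-trimethylcyclohex-2-en-1-yl]nona-2,6-dien-1-yl]oxy}diphenylsilane | CC(C)(C)[Si](c1ccccc1)(c1ccccc1)OC/C=C(\C)CC/C=C(\C)CC[C@@H]1C(C)=CCCC1(C)C | intermediate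
16 | (2E,6E)-3,7-dimethyl-9-[(1S)-2,6,6-trimethylcyclohex-2-en-1-yl]nona-2,6-dien-1-ol | OC/C=C(\C)CC/C=C(\C)CC[C@@H]1C(C)=CCCC1(C)C | intermediate
17 | oleic acid, (9Z)-octadec-9-enoic acid | CCCCCCCC/C=C\CCCCCCCC(=O)O | starting material
18 | (2E,6E)-3,7-dimethyl-9-[(1S)-2,6,6-trimethylcyclohex-2-en-1-yl]nona-2,6-dien-1-yl (9Z)-octadec-9-enoate | CCCCCCCC/C=C\CCCCCCCC(=O)OC/C=C(\C)CC/C=C(\C)CC[C@@H]1C(C)=CCCC1(C)C | target

**Step count and risks**

Total steps: 11. Longest linear sequence: 8 steps (steps 1–3 then 7–11, or steps 4–11).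

Steps most likely to fail:

Step 8. The lithium enolate, which carries the bulky ring on its carbon, may fragment to a ketene and the allylic alkoxide before it is silylated, or may be C-silylated. The hindered ketene acetal may also rearrange only sluggishly, and a competing boat transition state would erode the E geometry. The fallback replaces the tethered rearrangement by an intermolecular enolate alkylation that forms the same C8–C9 bond. It sets out from 7 and 5 and comes back at 13. Allylic oxidation of 7 with catalytic SeO2 and t-BuOOH in CH2Cl2 should give (2E,6E)-8-[(tert-butyldiphenylsilyl)oxy]-2,6-dimethylocta-2,6-dien-1-ol F1 with the E geometry typical of this oxidation. Appel bromination (CBr4, PPh3, CH2Cl2, 0 °C) should give tert-butyl{[(2E,6E)-8-bromo-3,7-dimethylocta-2,6-dien-1-yl]oxy}diphenylsilane F2. The dianion of 5 (LDA, 2.1 equiv, THF/DMPU, 0 °C) is then alkylated at its α-carbon by F2 in an SN2 reaction at the primary allylic carbon, which should deliver 13 after acidic work-up.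

Step 9. Acylation of the thiohydroxamic acid by the α-branched acid, which is flanked by the hindered ring, may be slow. The C9 radical may attack one of the homoallylic olefins before hydrogen transfer, and thiyl radicals may scramble the geometry of the trisubstituted olefins. The fallback removes the one-carbon helper by organometallic decarbonylation instead of radical decarboxylation. It sets out from 13 and comes back at 15. Reduction with LiAlH4 (THF, 0 °C) should give (4E,8E)-10-[(tert-butyldiphenylsilyl)oxy]-4,8-dimethyl-2-[(1S)-2,6,6-trimethylcyclohex-2-en-1-yl]deca-4,8-dien-1-ol F3. Dess–Martin oxidation should give (4E,8E)-10-[(tert-butyldiphenylsilyl)oxy]-4,8-dimethyl-2-[(1S)-2,6,6-trimethylcyclohex-2-en-1-yl]deca-4,8-dienal F4. Tsuji–Wilkinson decarbonylation with stoichiometric RhCl(PPh3)3 in toluene at reflux should then give 15.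

Step 5. The peracid may discriminate poorly between the two trisubstituted olefins and may over-oxidise to the bis-epoxide. The fallback goes through a halohydrin. It sets out from 7 and comes back at 8. NBS in aqueous THF at 0 °C, which is known to favour the terminal olefin of polyprenyl chains, should give (6E)-3-bromo-8-[(tert-butyldiphenylsilyl)oxy]-2,6-dimethyloct-6-en-2-ol F5. K2CO3 in MeOH should then close it to epoxide 8.

Further compounds
F1 | step 8 | (2E,6E)-8-[(tert-butyldiphenylsilyl)oxy]-2,6-dimethylocta-2,6-dien-1-ol | OC/C(C)=C/CC/C(C)=C/CO[Si](c1ccccc1)(c1ccccc1)C(C)(C)C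
F2 | step 8 | tert-butyl{[(2E,6E)-8-bromo-3,7-dimethylocta-2,6-dien-1-yl]oxy}diphenylsilane | BrC/C(C)=C/CC/C(C)=C/CO[Si](c1ccccc1)(c1ccccc1)C(C)(C)C
F3 | step 9 | (4E,8E)-10-[(tert-butyldiphenylsilyl)oxy]-4,8-dimethyl-2-[(1S)-2,6,6-trimethylcyclohex-2-en-1-yl]deca-4,8-dien-1-ol | OCC(C/C(C)=C/CC/C(C)=C/CO[Si](c1ccccc1)(c1ccccc1)C(C)(C)C)[C@@H]1C(C)=CCCC1(C)C
F4 | step 9 | (4E,8E)-10-[(tert-butyldiphenylsilyl)oxy]-4,8-dimethyl-2-[(1S)-2,6,6-trimethylcyclohex-2-en-1-yl]deca-4,8-dienal | O=CC(C/C(C)=C/CC/C(C)=C/CO[Si](c1ccccc1)(c1ccccc1)C(C)(C)C)[C@@H]1C(C)=CCCC1(C)C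
F5 | step 5 | (6E)-3-bromo-8-[(tert-butyldiphenylsilyl)oxy]-2,6-dimethyloct-6-en-2-ol | CC(C)(O)C(Br)CC/C(C)=C/CO[Si](c1ccccc1)(c1ccccc1)C(C)(C)C
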